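The cyclodecene ring (numbered C1 methyl-bearing alkene carbon, C2, C3 enone carbonyl, C4 isopropyl, C5, C6 acyloxy, C7 carbinol, C8 ketone, C9, C10) hides a 1,5-diene, C2=C1–C10–C9–C8=C7, at the enol level of its C7/C8 ketol. Cutting C9–C10 by a retro-[3,3] shift contracts the ring to a trans-1,2-dialkenylcyclohexanol made from (R)-cryptone. In one operation the anionic oxy-Cope rearrangement closes the ten-membered ring, sets the (E)-C1=C2 alkene and gives a planar-chiral C7 enolate, trapped as its triflate. Methylation and peripheral oxidation of the C8 enol ether then relay this chirality into the C7 carbinol; late esterification adds the epoxyangelate.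

Key step: step 9

Remark: the cyclodecene numbering above is used for 13–19 and 25, ordinary cyclohexane numbering for 2–12 (C3–C6 are the same atoms in both); (1R,5S)-(+)-nopinone and angelic acid are taken as commercial.

Step 1
Reactants: 1 (1R,5S)-(+)-nopinone
Product: 2 (4R)-4-isopropylcyclohex-2-en-1-one ((R)-cryptone)
Conditions: AlCl3, CH2Cl2, 0 °C to rt
Reagents that add atoms: none
Why: Lewis-acid-induced opening of the strained cyclobutane at the C1–C6 bond next to the carbonyl group, followed by hydride shift within the enolate/tertiary cation pair (a known net isomerisation of nopinone), gives the conjugated enone while the C5 stereocentre is untouched and becomes C4 (R).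

Step 2
Reactants: 2 (R)-cryptone
Product: 3 (5R)-2-(tert-butyldimethylsilyloxy)-5-isopropylcyclohexa-1,3-diene
Conditions: LDA, THF, −78 °C; TBSOTf, −78 °C
Reagents that add atoms: tert-butyldimethylsilyl triflate CC(C)(C)[Si](C)(C)OS(=O)(=O)C(F)(F)F
Why: Kinetic alpha-prime deprotonation of the enone and O-silylation (silyl enol ether formation) give the cross-conjugated 2-silyloxydiene and leave the remote stereocentre alone.

Step 3
Reactants: 3 silyloxydiene
Product: 5 (4R,6R)-6-(tert-butyldimethylsilyloxy)-4-isopropylcyclohex-2-en-1-one (cis), via trans-silyloxy enone 4 (not isolated)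
Conditions: mCPBA, NaHCO3, CH2Cl2, −20 °C; crude product then DBU (cat.), toluene, 50 °C
Reagents that add atoms: mCPBA OOC(=O)c1cccc(Cl)c1
Why: Rubottom oxidation epoxidises the electron-rich enol ether bond and 1,4-silyl migration gives the alpha-silyloxy enone, expected mainly anti to the isopropyl group (4), and base-catalysed epimerisation through the cross-conjugated dienolate should then collect the material as the more stable cis isomer with both substituents pseudo-equatorial, which sets C6 (R) under thermodynamic control.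

Step 4
Reactants: 5 cis-silyloxy enone
Product: 6 (4R,6R)-6-(tert-butyldimethylsilyloxy)-2-iodo-4-isopropylcyclohex-2-en-1-one
Conditions: I2, pyridine/CH2Cl2, rt
Reagents that add atoms: iodine II
Why: alpha-Iodination of an enone by reversible conjugate addition of pyridine, iodination of the enolate and elimination is a standard reaction that touches neither stereocentre nor the silyl ether.

Step 5
Reactants: 6 iodoenone
Product: 7 (4R,6R)-6-(tert-butyldimethylsilyloxy)-4-isopropyl-2-(prop-1-en-2-yl)cyclohex-2-en-1-one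
Conditions: isopropenylboronic acid pinacol ester, Pd(dppf)Cl2 (cat.), Cs2CO3, THF/H2O, rt
Reagents that add atoms: isopropenylboronic acid pinacol ester C=C(C)B1OC(C)(C)C(C)(C)O1
Why: Suzuki–Miyaura coupling of the activated 2-iodoenone proceeds under mild aqueous base that leaves the thermodynamically preferred C6 configuration unchanged, and the hindered cross-conjugated dienone is used at once to avoid Diels–Alder dimerisation.

Step 6
Reactants: 7 dienone
Product: 9 (2S,3R,4R,6R)-6-(tert-butyldimethylsilyloxy)-3-hydroxy-4-isopropyl-2-(prop-1-en-2-yl)cyclohexan-1-one (all-equatorial), via boryl ketone 8 (not isolated)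
Conditions: B2pin2, CuCl (cat.), Xantphos (cat.), NaOtBu (cat.), MeOH, THF, rt; then NaBO3·4H2O, THF/H2O, rt
Reagents that add atoms: bis(pinacolato)diboron CC1(C)OB(OC1(C)C)B1OC(C)(C)C(C)(C)O1 (boron of 8); sodium perborate [Na+].[O-]OB=O
Why: Copper-catalysed conjugate borylation delivers boron to C3 anti to the neighbouring isopropyl group, alpha-protonation of the dienolate by methanol leaves the isopropenyl group out of conjugation and equatorial, and stereoretentive perborate oxidation of the C–B bond gives the all-equatorial aldol, whose two new centres serve only as relay elements and are erased later.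

Step 7
Reactants: 9 aldol
Product: 10 (2S,3R,4R,6R)-6-(tert-butyldimethylsilyloxy)-4-isopropyl-2-(prop-1-en-2-yl)-3-(triethylsilyloxy)cyclohexan-1-one
Conditions: TESOTf, 2,6-lutidine, CH2Cl2, −78 °C
Reagents that add atoms: triethylsilyl triflate CC[Si](CC)(CC)OS(=O)(=O)C(F)(F)F
Why: Silylation with the triflate and a hindered pyridine base at low temperature protects the aldol hydroxyl group faster than dehydration or retro-aldol cleavage can occur.

Step 8
Reactants: 10 bis-silyloxy ketone
Product: 11 (1S,2S,3R,4R,6R)-6-(tert-butyldimethylsilyloxy)-1-(1-ethoxyvinyl)-4-isopropyl-2-(prop-1-en-2-yl)-3-(triethylsilyloxy)cyclohexan-1-ol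
Conditions: ethyl vinyl ether, t-BuLi, THF, −78 to 0 °C; anhydrous CeCl3, −78 °C; then 10, −78 °C; aqueous work-up
Reagents that add atoms: ethyl vinyl ether C=COCC
Why: 1,2-Addition of the weakly basic organocerium form of 1-ethoxyvinyllithium outruns enolisation and beta-elimination, and equatorial attack, the normal course for 2-alkylcyclohexanones of the menthone type, places the new alkenyl group trans to the isopropenyl group and the hydroxyl group axial, which sets C1 (S), the centre that later controls C7 of the target.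

Step 9
Reactants: 11 dialkenyl carbinol
Product: 14 (1E,3R,4R,6R,7E)-6-(tert-butyldimethylsilyloxy)-8-ethoxy-4-isopropyl-1-methyl-3-(triethylsilyloxy)cyclodeca-1,7-dien-7-yl triflate, via potassium alkoxide 12 (not isolated), via potassium enolate 13 (not isolated)
Conditions: KH, 18-crown-6, THF, 0 to 40 °C; then −78 °C, N-(5-chloro-2-pyridyl)bis(trifluoromethanesulfonimide)
Reagents that add atoms: N-(5-chloro-2-pyridyl)bis(trifluoromethanesulfonimide) FC(F)(F)S(=O)(=O)N(c1ccc(Cl)cn1)S(=O)(=O)C(F)(F)F; potassium hydride [K+].[H-] (potassium of 12 and 13)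
Why: KH converts 11 into the crown-ether-separated potassium alkoxide 12, whose oxyanion accelerates a concerted suprafacial [3,3]-sigmatropic shift in which the terminal CH2 of the ethoxyvinyl group bonds to the terminal CH2 of the isopropenyl group (new C9–C10 bond) while the cyclohexane C1–C2 bond breaks. The closest known reaction type is the anionic oxy-Cope ring expansion of trans-1,2-dialkenylcyclohexanols to cyclodec-5-enones, a classical entry to germacranes. The ten-membered ring is closed by four-atom ring expansion through a six-centre chair transition state and not by end-to-end cyclisation, so no dilution is needed and formation of enolate 13 makes the step irreversible. No sp3 centre is created: because both alkenyl groups are equatorial and trans, the ring bonds to C3 and C6 lie equatorial on the chair, which gives the (E)-C1=C2 alkene and the in-ring trans C7=C8 enolate, and the carbinol configuration is turned into planar chirality of that unit, whose inner face is covered by C1=C2. The step needs regiochemical and geometric integrity of the enolate, which is secured because hydrogen is the only by-product of KH, so no proton source can move the enolate towards C6 before O-sulfonylation at −78 °C gives 14. The silyl ethers, C3, C4 and C6 are spectators, and a reversible 1,2-silyl shift to the alkoxide would be drained by the rearrangement.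

Step 10
Reactants: 14 enol triflate
Product: 15 (1E,3R,4R,6R,7Z)-6-(tert-butyldimethylsilyloxy)-8-ethoxy-4-isopropyl-1,7-dimethyl-3-(triethylsilyloxy)cyclodeca-1,7-diene (C6 and C9 trans across C7=C8)
Conditions: MeMgBr, Fe(acac)3 (cat.), THF/NMP, −30 to 0 °C; used cold without storage
Reagents that add atoms: methylmagnesium bromide C[Mg]Br
Why: Iron-catalysed Kumada-type cross-coupling of alkenyl triflates with methylmagnesium bromide is fast below 0 °C and retains the double-bond geometry, so the tetrasubstituted enol ether forms under conditions where the strained (E,E)-1,5-diene should not revert by Cope rearrangement.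

Step 11
Reactants: 15 enol ether
Product: 18 (1E,3R,4R,6R,7S)-3,6,7-trihydroxy-4-isopropyl-1,7-dimethylcyclodec-1-en-8-one, via ethoxy epoxide 16 (not isolated), via bis-silyl ketol 17 (not isolated)
Conditions: DMDO (1 equiv), acetone/CH2Cl2, −78 °C; then 48% aq HF, MeCN, 0 °C
Reagents that add atoms: dimethyldioxirane CC1(C)OO1; water O
Why: Epoxidation by DMDO picks the most electron-rich alkene, the tetrasubstituted enol ether, whose inner face is blocked by the ring because neither its methyl nor its ethoxy group can swing through a ten-membered ring, so oxygen arrives on the outer face (opposite to the former bond to C2) and sets C7 (S), after which aqueous HF hydrolyses the alkoxy epoxide to the alpha-hydroxy ketone (Rubottom-type oxidation of an enol ether) and cleaves both silyl ethers.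

Step 12
Reactants: 18 triol ketone
Product: 19 (1E,4R,6R,7S)-6,7-dihydroxy-4-isopropyl-1,7-dimethylcyclodec-1-ene-3,8-dione
Conditions: MnO2, CH2Cl2, rt
Reagents that add atoms: none
Why: Manganese dioxide oxidises only the allylic C3 alcohol, so the saturated C6 and tertiary C7 hydroxyl groups survive and the transient C3 centre is erased without epimerising C4.

Step 13
Reactants: 20 angelic acid ((Z)-2-methylbut-2-enoic acid)
Product: 21 (Z)-2-methylbut-2-en-1-ol
Conditions: LiAlH4, Et2O, 0 °C
Reagents that add atoms: none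
Why: Hydride reduction of the carboxylic acid with LiAlH4 gives the allylic alcohol and keeps the (Z) geometry.

Step 14
Reactants: 21 (Z)-2-methylbut-2-en-1-ol
Product: 22 (2S,3R)-2,3-epoxy-2-methylbutan-1-ol
Conditions: Ti(OiPr)4 (cat.), L-(+)-diethyl tartrate (cat.), t-BuOOH, 4 Å MS, CH2Cl2, −20 °C
Reagents that add atoms: tert-butyl hydroperoxide CC(C)(C)OO
Why: Sharpless asymmetric epoxidation with the L-(+)-tartrate catalyst gives the (2S) epoxy alcohol series, and stereospecific syn oxygen transfer to the (Z)-alkene fixes C3 as (R) with the hydroxymethyl and C3 methyl groups cis.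

Step 15
Reactants: 22 epoxy alcohol
Product: 23 (2R,3R)-2,3-epoxy-2-methylbutanoic acid (epoxyangelic acid)
Conditions: TEMPO (cat.), PhI(OAc)2, MeCN/H2O, 0 °C to rt
Reagents that add atoms: water O
Why: Oxoammonium-catalysed (TEMPO) oxidation through the aldehyde hydrate reaches the acid under nearly neutral conditions that spare the epoxide, and the C2 descriptor changes to (R) only through the change in CIP ranking.

Step 16
Reactants: 19 dihydroxy dione, 23 epoxyangelic acid
Product: 25 target CNP0389889.1, via mixed anhydride 24 (not isolated)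
Conditions: 23, 2,4,6-trichlorobenzoyl chloride, Et3N, toluene, rt; then 19, DMAP, toluene, rt
Reagents that add atoms: 2,4,6-trichlorobenzoyl chloride O=C(Cl)c1c(Cl)cc(Cl)cc1Cl (atoms of 24 only)
Why: Yamaguchi esterification through the mixed anhydride acylates the secondary C6 hydroxyl group in preference to the tertiary, hydrogen-bonded C7 hydroxyl group and proceeds with retention at C6 and at both epoxide carbons.

Compound list
1 | (1R,5S)-(+)-nopinone | CC1(C)[C@H]2CCC(=O)[C@@H]1C2 | starting material
2 | (4R)-4-isopropylcyclohex-2-en-1-one ((R)-cryptone) | O=C1C=C[C@@H](C(C)C)CC1 | intermediate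
3 | (5R)-2-(tert-butyldimethylsilyloxy)-5-isopropylcyclohexa-1,3-diene | CC(C)(C)[Si](C)(C)OC1=CC[C@H](C(C)C)C=C1 | intermediate
4 | (4R,6S)-6-(tert-butyldimethylsilyloxy)-4-isopropylcyclohex-2-en-1-one (trans) | O=C1C=C[C@@H](C(C)C)C[C@@H]1O[Si](C)(C)C(C)(C)C | intermediate
5 | (4R,6R)-6-(tert-butyldimethylsilyloxy)-4-isopropylcyclohex-2-en-1-one (cis) | O=C1C=C[C@@H](C(C)C)C[C@H]1O[Si](C)(C)C(C)(C)C | intermediate
6 | (4R,6R)-6-(tert-butyldimethylsilyloxy)-2-iodo-4-isopropylcyclohex-2-en-1-one | O=C1C(I)=C[C@@H](C(C)C)C[C@H]1O[Si](C)(C)C(C)(C)C | intermediate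
7 | (4R,6R)-6-(tert-butyldimethylsilyloxy)-4-isopropyl-2-(prop-1-en-2-yl)cyclohex-2-en-1-one | O=C1C(C(C)=C)=C[C@@H](C(C)C)C[C@H]1O[Si](C)(C)C(C)(C)C | intermediate
8 | (2R,3R,4S,6R)-6-(tert-butyldimethylsilyloxy)-4-isopropyl-3-(pinacolatoboryl)-2-(prop-1-en-2-yl)cyclohexan-1-one | O=C1[C@@H](C(C)=C)[C@H](B2OC(C)(C)C(C)(C)O2)[C@@H](C(C)C)C[C@H]1O[Si](C)(C)C(C)(C)C | intermediate
9 | (2S,3R,4R,6R)-6-(tert-butyldimethylsilyloxy)-3-hydroxy-4-isopropyl-2-(prop-1-en-2-yl)cyclohexan-1-one | O=C1[C@@H](C(C)=C)[C@H](O)[C@@H](C(C)C)C[C@H]1O[Si](C)(C)C(C)(C)C | intermediate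
10 | (2S,3R,4R,6R)-6-(tert-butyldimethylsilyloxy)-4-isopropyl-2-(prop-1-en-2-yl)-3-(triethylsilyloxy)cyclohexan-1-one | O=C1[C@@H](C(C)=C)[C@H](O[Si](CC)(CC)CC)[C@@H](C(C)C)C[C@H]1O[Si](C)(C)C(C)(C)C | intermediate
11 | (1S,2S,3R,4R,6R)-6-(tert-butyldimethylsilyloxy)-1-(1-ethoxyvinyl)-4-isopropyl-2-(prop-1-en-2-yl)-3-(triethylsilyloxy)cyclohexan-1-ol | C=C(OCC)[C@]1(O)[C@@H](C(C)=C)[C@H](O[Si](CC)(CC)CC)[C@@H](C(C)C)C[C@H]1O[Si](C)(C)C(C)(C)C | intermediate
12 | potassium alkoxide of 11 | C=C(OCC)[C@]1([O-])[C@@H](C(C)=C)[C@H](O[Si](CC)(CC)CC)[C@@H](C(C)C)C[C@H]1O[Si](C)(C)C(C)(C)C.[K+] | intermediate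
13 | potassium C7 enolate of the ring-expanded cyclodecadiene (C6 and C9 trans across C7=C8) | C/C1=C\[C@H](O[Si](CC)(CC)CC)[C@@H](C(C)C)C[C@@H](O[Si](C)(C)C(C)(C)C)/C([O-])=C(OCC)/CC1.[K+] | intermediate
14 | (1E,3R,4R,6R,7E)-6-(tert-butyldimethylsilyloxy)-8-ethoxy-4-isopropyl-1-methyl-3-(triethylsilyloxy)cyclodeca-1,7-dien-7-yl triflate | C/C1=C\[C@H](O[Si](CC)(CC)CC)[C@@H](C(C)C)C[C@@H](O[Si](C)(C)C(C)(C)C)/C(OS(=O)(=O)C(F)(F)F)=C(OCC)/CC1 | intermediate
15 | (1E,3R,4R,6R,7Z)-6-(tert-butyldimethylsilyloxy)-8-ethoxy-4-isopropyl-1,7-dimethyl-3-(triethylsilyloxy)cyclodeca-1,7-diene | C/C1=C\[C@H](O[Si](CC)(CC)CC)[C@@H](C(C)C)C[C@@H](O[Si](C)(C)C(C)(C)C)/C(C)=C(OCC)/CC1 | intermediate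
16 | (7S,8S)-7,8-epoxide of 15 (8-ethoxy epoxide) | C/C1=C\[C@H](O[Si](CC)(CC)CC)[C@@H](C(C)C)C[C@@H](O[Si](C)(C)C(C)(C)C)[C@]2(C)O[C@@]2(OCC)CC1 | intermediate
17 | (1E,3R,4R,6R,7S)-6-(tert-butyldimethylsilyloxy)-7-hydroxy-4-isopropyl-1,7-dimethyl-3-(triethylsilyloxy)cyclodec-1-en-8-one | C/C1=C\[C@H](O[Si](CC)(CC)CC)[C@@H](C(C)C)C[C@@H](O[Si](C)(C)C(C)(C)C)[C@](C)(O)C(=O)CC1 | intermediate
18 | (1E,3R,4R,6R,7S)-3,6,7-trihydroxy-4-isopropyl-1,7-dimethylcyclodec-1-en-8-one | C/C1=C\[C@H](O)[C@@H](C(C)C)C[C@@H](O)[C@](C)(O)C(=O)CC1 | intermediate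
19 | (1E,4R,6R,7S)-6,7-dihydroxy-4-isopropyl-1,7-dimethylcyclodec-1-ene-3,8-dione | C/C1=C\C(=O)[C@@H](C(C)C)C[C@@H](O)[C@](C)(O)C(=O)CC1 | intermediate
20 | angelic acid | C/C=C(/C)C(=O)O | starting material
21 | (Z)-2-methylbut-2-en-1-ol | C/C=C(/C)CO | intermediate
22 | (2S,3R)-2,3-epoxy-2-methylbutan-1-ol | OC[C@]1(C)O[C@@H]1C | intermediate
23 | (2R,3R)-2,3-epoxy-2-methylbutanoic acid | OC(=O)[C@]1(C)O[C@@H]1C | intermediate
24 | (2R,3R)-2,3-epoxy-2-methylbutanoic 2,4,6-trichlorobenzoic anhydride | O=C(OC(=O)[C@]1(C)O[C@@H]1C)c1c(Cl)cc(Cl)cc1Cl | intermediate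
25 | (1E,4R,6R,7S)-7-hydroxy-4-isopropyl-1,7-dimethyl-3,8-dioxocyclodec-1-en-6-yl (2R,3R)-2,3-epoxy-2-methylbutanoate | C/C1=C\C(=O)[C@@H](C(C)C)C[C@@H](OC(=O)[C@]2(C)O[C@@H]2C)[C@](C)(O)C(=O)CC1 | target

Total step count: 16. Longest linear sequence: 13 steps (steps 1–12 and 16).

Steps most likely to fail

**Step 10.**
- What may go wrong: activation of the crowded, electron-rich tetrasubstituted C–O bond is slow. Reduction of the triflate, or Cope reversion of the strained 1,5-diene to a divinylcyclohexane, then overtakes methyl transfer.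
- The fallback sets out from 10 and returns at 19. It makes the C7 methyl group from the C7 carbonyl carbon instead of by cross-coupling.
- Ketone 10 is treated with vinylmagnesium bromide and CeCl3 to give the vinyl carbinol F1.
- KH and 18-crown-6 bring about the same ring expansion. The enolate is hydroxylated at C8 with 2-(phenylsulfonyl)-3-phenyloxaziridine (Davis oxidation) and silylated in the flask with TESCl to give the silyloxy ketone F2, whose C8 centre is inconsequential.
- Petasis olefination with Cp2TiMe2 gives the exocyclic alkene F3, and PPTS in ethanol removes both triethylsilyl groups to give the diol F4.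
- Dess–Martin oxidation gives the dienedione F5.
- Mukaiyama-type reductive hydroxylation (Mn(dpm)3, PhSiH3, O2, then P(OEt)3) of the more reactive 1,1-disubstituted enone, with oxygen capture on the peripheral face, gives the silyl ketol F6. HF·pyridine then gives 19.

**Step 9.**
- What may go wrong: O-sulfonylation of the hindered, electron-rich potassium enolate is slower than proton exchange with unreacted carbinol or than silyl migration. The position and geometry of the C7=C8 unit are then scrambled before it is fixed.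
- The fallback sets out from 11 and returns at 15, bypassing 14.
- Enolate 13 is generated as before but intercepted with the smaller, harder electrophile diphenyl chlorophosphate to give the enol phosphate F7.
- F7 is methylated with AlMe3 under Pd(PPh3)4 catalysis in 1,2-dichloroethane at rt. This is the aluminium/palladium alkylation of enol phosphates, a different leaving group and a different carbon–carbon bond-forming manifold.

**Step 6.**
- What may go wrong: gamma-protonation of the dienolate or base-induced migration of the isopropenyl double bond into conjugation, and dehydration of the aldol during the oxidative work-up.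
- The fallback sets out from 7 and returns at 9. It brings in the C3 oxygen as an electrophile-free epoxide instead of through boron.
- Nucleophilic epoxidation of the enone double bond (t-BuOOH, DBU, CH2Cl2), anti to the isopropyl group, gives the epoxy ketone F8.
- Reductive opening at the alpha carbon with the phenylselenide reagent made from (PhSe)2 and NaBH4 in ethanol/acetic acid gives 9 after protonation to the equatorial isopropenyl isomer.

Further compounds
F1 | step 10 | (1S,2S,3R,4R,6R)-6-(tert-butyldimethylsilyloxy)-4-isopropyl-2-(prop-1-en-2-yl)-3-(triethylsilyloxy)-1-vinylcyclohexan-1-ol | C=C[C@]1(O)[C@@H](C(C)=C)[C@H](O[Si](CC)(CC)CC)[C@@H](C(C)C)C[C@H]1O[Si](C)(C)C(C)(C)C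
F2 | step 10 | (1E,3R,4R,6R,8S)-6-(tert-butyldimethylsilyloxy)-4-isopropyl-1-methyl-3,8-bis(triethylsilyloxy)cyclodec-1-en-7-one | C/C1=C\[C@H](O[Si](CC)(CC)CC)[C@@H](C(C)C)C[C@@H](O[Si](C)(C)C(C)(C)C)C(=O)[C@@H](O[Si](CC)(CC)CC)CC1
F3 | step 10 | (1E,3R,4R,6R,8S)-6-(tert-butyldimethylsilyloxy)-4-isopropyl-1-methyl-7-methylidene-3,8-bis(triethylsilyloxy)cyclodec-1-ene | C/C1=C\[C@H](O[Si](CC)(CC)CC)[C@@H](C(C)C)C[C@@H](O[Si](C)(C)C(C)(C)C)C(=C)[C@@H](O[Si](CC)(CC)CC)CC1
F4 | step 10 | (1E,3R,4R,6R,8S)-6-(tert-butyldimethylsilyloxy)-4-isopropyl-1-methyl-7-methylidenecyclodec-1-ene-3,8-diol | C/C1=C\[C@H](O)[C@@H](C(C)C)C[C@@H](O[Si](C)(C)C(C)(C)C)C(=C)[C@@H](O)CC1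
F5 | step 10 | (1E,4R,6R)-6-(tert-butyldimethylsilyloxy)-4-isopropyl-1-methyl-7-methylidenecyclodec-1-ene-3,8-dione | C/C1=C\C(=O)[C@@H](C(C)C)C[C@@H](O[Si](C)(C)C(C)(C)C)C(=C)C(=O)CC1
F6 | step 10 | (1E,4R,6R,7S)-6-(tert-butyldimethylsilyloxy)-7-hydroxy-4-isopropyl-1,7-dimethylcyclodec-1-ene-3,8-dione | C/C1=C\C(=O)[C@@H](C(C)C)C[C@@H](O[Si](C)(C)C(C)(C)C)[C@](C)(O)C(=O)CC1
F7 | step 9 | (1E,3R,4R,6R,7E)-6-(tert-butyldimethylsilyloxy)-8-ethoxy-4-isopropyl-1-methyl-3-(triethylsilyloxy)cyclodeca-1,7-dien-7-yl diphenyl phosphate | C/C1=C\[C@H](O[Si](CC)(CC)CC)[C@@H](C(C)C)C[C@@H](O[Si](C)(C)C(C)(C)C)/C(OP(=O)(Oc2ccccc2)Oc2ccccc2)=C(OCC)/CC1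
F8 | step 6 | 2,3-epoxide of 7 with the oxirane anti to the isopropyl group (2,3-epoxy-6-(tert-butyldimethylsilyloxy)-4-isopropyl-2-(prop-1-en-2-yl)cyclohexan-1-one) | O=C1[C@]2(C(C)=C)O[C@@H]2[C@@H](C(C)C)C[C@H]1O[Si](C)(C)C(C)(C)C
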